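**Retrosynthetic overview**

1. The seven phenols are carried as benzyl ethers and the cis-stilbene as a diarylalkyne: 26 ⇐ 25 (BCl3 debenzylation) ⇐ 24 (syn-semihydrogenation).
2. The two aryl–C(sp3) bonds (C3'–resorcinol ring and C3–C4' of ring B) are cut to dihydrobenzofuran-3-carboxylic acids and arylboronic acids; each is made by nickel-catalysed decarboxylative arylation, in which the C2 aryl group directs the incoming aryl trans.
3. Both 2-aryl-2,3-dihydrobenzofuran-3-carboxylates come from oxidative ring contraction of enantiomeric 5-triflyloxyflavanones: the (2S) series from naringenin, the (2R) series by asymmetric conjugate addition to a chromone. The 5-O-triflates become the alkyne (unit 1) and the boronic acid (unit 2).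
4. Enabling feature: each dihydrofuran ring O1–C2–C3–C3a–C7a is a flavanone C ring that has lost C4. Ring A, O1 and the C2 stereocentre with its 4-hydroxyphenyl group are already present in (2S)-naringenin (its 5-oxygen sits where the styryl carbon is needed). C3a is para to the C6 oxygen and ortho to O1, so it is an electron-rich carbon that shifts readily from C4 to C3.
5. Ring order: the dihydrofuran ring of unit 1 (step 3) and that of unit 2 (step 9) are closed on separate fragments. No ring is formed after the fragments are joined.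

Key step: step 3

Assumption: (2S)-naringenin is used as the purchased single enantiomer, and every step before the ring contraction is run without strong base so that the flavanone does not racemise by retro-oxa-Michael opening.
Locants: unit 1 is O1/C2/C3/C3a/C4–C7/C7a on ring A (styryl at C4); unit 2 carries primed locants on ring B; flavanones keep chroman numbering (C4a there becomes C3a).

**Route**

Step 1
Reactants: 1 (2S)-naringenin
Product: 2 (2S)-7-(benzyloxy)-2-[4-(benzyloxy)phenyl]-5-hydroxychroman-4-one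
Conditions: BnOH (2.2 equiv), PPh3, DIAD, THF, 0 °C to rt
Reagents that add atoms: benzyl alcohol, OCc1ccccc1
Why: Mitsunobu etherification alkylates the two free, more acidic phenols (7-OH and 4'-OH) while the 5-OH, held in a hydrogen bond to the C4 carbonyl, stays untouched, and the base-free medium avoids opening of the flavanone ring, so C2 keeps its configuration.

Step 2
Reactants: 2 (2S)-7-(benzyloxy)-2-[4-(benzyloxy)phenyl]-5-hydroxychroman-4-one
Product: 3 (2S)-7-(benzyloxy)-2-[4-(benzyloxy)phenyl]-4-oxochroman-5-yl trifluoromethanesulfonate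
Conditions: Tf2O, pyridine, CH2Cl2, −20 to 0 °C
Reagents that add atoms: trifluoromethanesulfonic anhydride, O=S(=O)(OS(=O)(=O)C(F)(F)F)C(F)(F)F
Why: O-sulfonylation of the remaining chelated phenol turns the 5-oxygen into the later cross-coupling handle and frees the C4 carbonyl from its hydrogen bond, which should ease ketal formation in step 3; the weak base and low temperature leave C2 intact.

Step 3
Reactants: 3 (2S)-7-(benzyloxy)-2-[4-(benzyloxy)phenyl]-4-oxochroman-5-yl trifluoromethanesulfonate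
Product: 6 methyl (2S,3S)-6-(benzyloxy)-2-[4-(benzyloxy)phenyl]-4-(trifluoromethanesulfonyloxy)-2,3-dihydro-1-benzofuran-3-carboxylate, via methyl enol ether 4 (not isolated), via trans-3-iodanyl dimethyl ketal 5 (not isolated)
Conditions: PhI(OAc)2, conc. H2SO4, HC(OMe)3, rt
Reagents that add atoms: trimethyl orthoformate, COC(OC)OC
Why: Acid and HC(OMe)3 convert the C4 ketone into its methyl enol ether 4, the electrophilic trivalent iodine reagent adds to C3 on the face anti to the C2 aryl group while methanol closes the ketal (5), and the ring A carbon C4a (C3a of the product), antiperiplanar to the C3–I bond in the diequatorial conformer, then shifts from C4 to C3 with loss of PhI while the two methoxy groups stabilise the cation left at C4, which collapses to the methyl ester. The closest known reaction is the oxidative ring contraction of flavanones to trans-2-aryl-2,3-dihydrobenzofuran-3-carboxylates with PhI(OAc)2 or Tl(NO3)3 in trimethyl orthoformate, a reaction type that leaves C2 untouched. The dihydrofuran ring O1–C2–C3–C3a–C7a is closed by this suprafacial 1,2-aryl shift, a six-to-five ring contraction through a bridged arenium (phenonium-type) transition state in which the C3–C3a bond forms as the C4–C3a bond breaks. The C2 stereocentre of naringenin is kept, and the new C3 stereocentre results from anti iodination followed by inversion at C3 during the shift, which should give the 2,3-trans ester (also the thermodynamically preferred epimer). The step needs migration of ring A in preference to the 2,3-shift of the C2 aryl group (isoflavone) and to elimination (flavone); this is secured by the ketal, which supplies the push for the C4-to-C3 shift, by the benzyloxy group para and the ring oxygen ortho to the migrating carbon, and by the equatorial C2 aryl group, which cannot become antiperiplanar to the C3–I bond without a ring flip.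

Step 4
Reactants: 6 methyl (2S,3S)-6-(benzyloxy)-2-[4-(benzyloxy)phenyl]-4-(trifluoromethanesulfonyloxy)-2,3-dihydro-1-benzofuran-3-carboxylate; 7 1-(benzyloxy)-4-ethynylbenzene
Product: 8 methyl (2S,3S)-6-(benzyloxy)-2-[4-(benzyloxy)phenyl]-4-{[4-(benzyloxy)phenyl]ethynyl}-2,3-dihydro-1-benzofuran-3-carboxylate
Conditions: PdCl2(PPh3)2, CuI, n-Bu4NI, Et3N, DMF, 70 °C
Reagents that add atoms: none
Why: Sonogashira coupling of the aryl triflate (oxidative addition to zerovalent palladium, transmetalation from the copper acetylide) installs the two-carbon bridge and the third phenol ring as a diarylalkyne, a masked cis-stilbene that should be inert to the later radical couplings; the trans ester is the stable epimer, so Et3N cannot erode C3.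

Step 5
Reactants: 8 methyl (2S,3S)-6-(benzyloxy)-2-[4-(benzyloxy)phenyl]-4-{[4-(benzyloxy)phenyl]ethynyl}-2,3-dihydro-1-benzofuran-3-carboxylate
Product: 9 (2S,3S)-6-(benzyloxy)-2-[4-(benzyloxy)phenyl]-4-{[4-(benzyloxy)phenyl]ethynyl}-2,3-dihydro-1-benzofuran-3-carboxylic acid
Conditions: LiOH, THF–MeOH–H2O, 40 °C; then aq. HCl to pH 3
Reagents that add atoms: lithium hydroxide, [Li+].[OH-]
Why: Saponification (acyl–oxygen cleavage by hydroxide) frees the acid for decarboxylative coupling; C3 is already the more stable trans epimer, C2 has no acidic hydrogen, and benzyl ethers and alkyne are stable to base.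

Step 6
Reactants: 10 5,7-dihydroxy-4H-chromen-4-one
Product: 11 7-(benzyloxy)-5-hydroxy-4H-chromen-4-one
Conditions: BnBr (1.05 equiv), K2CO3, acetone, reflux
Reagents that add atoms: benzyl bromide, BrCc1ccccc1
Why: Williamson etherification takes the acidic 7-OH selectively because the 5-OH is deactivated by its hydrogen bond to the chromone carbonyl.

Step 7
Reactants: 11 7-(benzyloxy)-5-hydroxy-4H-chromen-4-one
Product: 12 7-(benzyloxy)-4-oxo-4H-chromen-5-yl trifluoromethanesulfonate
Conditions: Tf2O, pyridine, CH2Cl2, 0 °C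
Reagents that add atoms: trifluoromethanesulfonic anhydride, O=S(=O)(OS(=O)(=O)C(F)(F)F)C(F)(F)F
Why: O-sulfonylation of the chelated phenol installs the ring B coupling handle and makes the chromone a stronger conjugate acceptor for step 8.

Step 8
Reactants: 12 7-(benzyloxy)-4-oxo-4H-chromen-5-yl trifluoromethanesulfonate; 13 [4-(benzyloxy)phenyl]boronic acid
Product: 14 (2R)-7-(benzyloxy)-2-[4-(benzyloxy)phenyl]-4-oxochroman-5-yl trifluoromethanesulfonate
Conditions: Pd(OCOCF3)2 (5 mol%), (S)-t-BuPyOx (6 mol%), NH4PF6, H2O, ClCH2CH2Cl, 60 °C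
Reagents that add atoms: none
Why: Asymmetric conjugate addition catalysed by divalent palladium with a pyridine-oxazoline ligand (transmetalation, enantio-determining insertion of the chromone C2=C3 bond into the Pd–aryl bond, protonolysis of the palladium enolate) sets C2 under catalyst control; the (S)-ligand is expected to give the (2R) series by the facial model that holds for cyclic enones (its antipode is used should the sense prove opposite), and the cycle does not pass through zerovalent palladium, so the aryl triflate should survive.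

Step 9
Reactants: 14 (2R)-7-(benzyloxy)-2-[4-(benzyloxy)phenyl]-4-oxochroman-5-yl trifluoromethanesulfonate
Product: 17 methyl (2R,3R)-6-(benzyloxy)-2-[4-(benzyloxy)phenyl]-4-(trifluoromethanesulfonyloxy)-2,3-dihydro-1-benzofuran-3-carboxylate, via enantiomeric methyl enol ether 15 (not isolated), via enantiomeric trans-3-iodanyl dimethyl ketal 16 (not isolated)
Conditions: PhI(OAc)2, conc. H2SO4, HC(OMe)3, rt
Reagents that add atoms: trimethyl orthoformate, COC(OC)OC
Why: The same oxidative flavanone ring contraction as in step 3 in the mirror-image series: anti iodination at C3 and the inverting 1,2-shift of the ring B carbon from C4 to C3 should give the 2,3-trans (2R,3R) ester with C2 unchanged.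

Step 10
Reactants: 17 methyl (2R,3R)-6-(benzyloxy)-2-[4-(benzyloxy)phenyl]-4-(trifluoromethanesulfonyloxy)-2,3-dihydro-1-benzofuran-3-carboxylate
Product: 18 [(2R,3R)-6-(benzyloxy)-2-[4-(benzyloxy)phenyl]-3-(methoxycarbonyl)-2,3-dihydro-1-benzofuran-4-yl]boronic acid
Conditions: B2(OH)4, Pd(OAc)2, XPhos, KOAc, MeOH, 60 °C
Reagents that add atoms: tetrahydroxydiboron, OB(O)B(O)O
Why: Miyaura borylation (oxidative addition of the aryl triflate to zerovalent palladium, transmetalation from the diboron reagent, reductive elimination) gives the boronic acid directly; the bulky biaryl phosphine tolerates the ortho substituent and KOAc is too weak a base to open or epimerise the ester.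

Step 11
Reactants: 9 (2S,3S)-6-(benzyloxy)-2-[4-(benzyloxy)phenyl]-4-{[4-(benzyloxy)phenyl]ethynyl}-2,3-dihydro-1-benzofuran-3-carboxylic acid; 18 [(2R,3R)-6-(benzyloxy)-2-[4-(benzyloxy)phenyl]-3-(methoxycarbonyl)-2,3-dihydro-1-benzofuran-4-yl]boronic acid
Product: 20 methyl (2R,3R)-6-(benzyloxy)-2-[4-(benzyloxy)phenyl]-4-[(2S,3S)-6-(benzyloxy)-2-[4-(benzyloxy)phenyl]-4-{[4-(benzyloxy)phenyl]ethynyl}-2,3-dihydro-1-benzofuran-3-yl]-2,3-dihydro-1-benzofuran-3-carboxylate, via tetrachlorophthalimide ester 19 (not isolated)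
Conditions: N-hydroxytetrachlorophthalimide, DIC, DMAP (cat.), CH2Cl2, rt; solvent exchange; then 18, NiCl2·6H2O, bathophenanthroline, Et3N, 1,4-dioxane–DMF, 75 °C
Reagents that add atoms: none
Why: Nickel-catalysed decarboxylative Suzuki-type coupling of a redox-active ester: single-electron reduction of 19 releases CO2 and the planar benzylic C3 radical, which the aryl–nickel species formed from 18 should capture on the face anti to the C2 aryl group before C–C reductive elimination, so C3 is set trans to C2 (3S) by substrate control while C2, C2' and C3' are untouched.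

Step 12
Reactants: 20 methyl ester of the coupled bis(dihydrobenzofuran)
Product: 21 (2R,3R)-6-(benzyloxy)-2-[4-(benzyloxy)phenyl]-4-[(2S,3S)-6-(benzyloxy)-2-[4-(benzyloxy)phenyl]-4-{[4-(benzyloxy)phenyl]ethynyl}-2,3-dihydro-1-benzofuran-3-yl]-2,3-dihydro-1-benzofuran-3-carboxylic acid
Conditions: LiOH, THF–MeOH–H2O, 50 °C; then aq. HCl to pH 3
Reagents that add atoms: lithium hydroxide, [Li+].[OH-]
Why: Saponification of the remaining methyl ester; C3' is the stable trans epimer and the other three stereocentres carry no acidic hydrogen.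

Step 13
Reactants: 21 carboxylic acid of the coupled bis(dihydrobenzofuran); 22 [3,5-bis(benzyloxy)phenyl]boronic acid
Product: 24 (2S,3S)-6-(benzyloxy)-2-[4-(benzyloxy)phenyl]-4-{[4-(benzyloxy)phenyl]ethynyl}-3-[(2R,3R)-6-(benzyloxy)-2-[4-(benzyloxy)phenyl]-3-[3,5-bis(benzyloxy)phenyl]-2,3-dihydro-1-benzofuran-4-yl]-2,3-dihydro-1-benzofuran, via tetrachlorophthalimide ester 23 (not isolated)
Conditions: N-hydroxytetrachlorophthalimide, DIC, DMAP (cat.), CH2Cl2, rt; solvent exchange; then 22 (3 equiv), NiCl2·6H2O, bathophenanthroline, Et3N, 1,4-dioxane–DMF, 75 °C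
Reagents that add atoms: none
Why: The same nickel-catalysed decarboxylative Suzuki-type arylation: the planar C3' radical from 23 should be captured by the unhindered aryl–nickel species anti to the C2' aryl group, which sets C3' trans to C2' (3'R) by substrate control.

Step 14
Reactants: 24 hepta-O-benzyl diarylalkyne
Product: 25 hepta-O-benzyl-cis-miyabenol C (Z alkene)
Conditions: H2 (1 atm), Pd/CaCO3 poisoned with Pb(OAc)2 (Lindlar catalyst), quinoline, EtOAc, rt
Reagents that add atoms: none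
Why: Semihydrogenation over lead-poisoned palladium delivers both hydrogens syn on the catalyst surface and stops at the alkene, which fixes the Z geometry; this catalyst does not hydrogenolyse benzyl ethers.

Step 15
Reactants: 25 hepta-O-benzyl-cis-miyabenol C
Product: 26 cis-miyabenol C
Conditions: BCl3, pentamethylbenzene, CH2Cl2, −78 °C; MeOH quench
Reagents that add atoms: none
Why: Lewis acid debenzylation at low temperature: BCl3 activates the ether oxygens and pentamethylbenzene traps the benzyl cations irreversibly, which should spare the Z alkene and the benzylic C–O bonds of both dihydrofuran rings; no stereocentre is involved.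

**Compound list**

1 | (2S)-naringenin, (2S)-5,7-dihydroxy-2-(4-hydroxyphenyl)chroman-4-one | O=C1C[C@@H](c2ccc(O)cc2)Oc2cc(O)cc(O)c12 | starting material
2 | (2S)-7-(benzyloxy)-2-[4-(benzyloxy)phenyl]-5-hydroxychroman-4-one | O=C1C[C@@H](c2ccc(OCc3ccccc3)cc2)Oc2cc(OCc3ccccc3)cc(O)c12 | intermediate
3 | (2S)-7-(benzyloxy)-2-[4-(benzyloxy)phenyl]-4-oxochroman-5-yl trifluoromethanesulfonate | O=C1C[C@@H](c2ccc(OCc3ccccc3)cc2)Oc2cc(OCc3ccccc3)cc(OS(=O)(=O)C(F)(F)F)c12 | intermediate
4 | (2S)-7-(benzyloxy)-2-[4-(benzyloxy)phenyl]-4-methoxy-2H-chromen-5-yl trifluoromethanesulfonate (methyl enol ether) | COC1=C[C@@H](c2ccc(OCc3ccccc3)cc2)Oc2cc(OCc3ccccc3)cc(OS(=O)(=O)C(F)(F)F)c12 | intermediate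
5 | (2R,3R)-3-[acetoxy(phenyl)-λ3-iodanyl]-7-(benzyloxy)-2-[4-(benzyloxy)phenyl]-4,4-dimethoxychroman-5-yl trifluoromethanesulfonate (iodanyl group trans to the C2 aryl group; C2 geometry as in 3) | COC1(OC)[C@H](I(OC(C)=O)c2ccccc2)[C@@H](c2ccc(OCc3ccccc3)cc2)Oc2cc(OCc3ccccc3)cc(OS(=O)(=O)C(F)(F)F)c12 | intermediate
6 | methyl (2S,3S)-6-(benzyloxy)-2-[4-(benzyloxy)phenyl]-4-(trifluoromethanesulfonyloxy)-2,3-dihydro-1-benzofuran-3-carboxylate (2,3-trans) | O=S(=O)(Oc1cc(OCc2ccccc2)cc2c1[C@H](C(=O)OC)[C@@H](c1ccc(OCc3ccccc3)cc1)O2)C(F)(F)F | intermediate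
7 | 1-(benzyloxy)-4-ethynylbenzene | C#Cc1ccc(OCc2ccccc2)cc1 | starting material
8 | methyl (2S,3S)-6-(benzyloxy)-2-[4-(benzyloxy)phenyl]-4-{[4-(benzyloxy)phenyl]ethynyl}-2,3-dihydro-1-benzofuran-3-carboxylate | C(#Cc1ccc(OCc2ccccc2)cc1)c1cc(OCc2ccccc2)cc2c1[C@H](C(=O)OC)[C@@H](c1ccc(OCc3ccccc3)cc1)O2 | intermediate
9 | (2S,3S)-6-(benzyloxy)-2-[4-(benzyloxy)phenyl]-4-{[4-(benzyloxy)phenyl]ethynyl}-2,3-dihydro-1-benzofuran-3-carboxylic acid | C(#Cc1ccc(OCc2ccccc2)cc1)c1cc(OCc2ccccc2)cc2c1[C@H](C(=O)O)[C@@H](c1ccc(OCc3ccccc3)cc1)O2 | intermediate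
10 | 5,7-dihydroxy-4H-chromen-4-one | O=c1ccoc2cc(O)cc(O)c12 | starting material
11 | 7-(benzyloxy)-5-hydroxy-4H-chromen-4-one | O=c1ccoc2cc(OCc3ccccc3)cc(O)c12 | intermediate
12 | 7-(benzyloxy)-4-oxo-4H-chromen-5-yl trifluoromethanesulfonate | O=c1ccoc2cc(OCc3ccccc3)cc(OS(=O)(=O)C(F)(F)F)c12 | intermediate
13 | [4-(benzyloxy)phenyl]boronic acid | OB(O)c1ccc(OCc2ccccc2)cc1 | starting material
14 | (2R)-7-(benzyloxy)-2-[4-(benzyloxy)phenyl]-4-oxochroman-5-yl trifluoromethanesulfonate | O=C1C[C@H](c2ccc(OCc3ccccc3)cc2)Oc2cc(OCc3ccccc3)cc(OS(=O)(=O)C(F)(F)F)c12 | intermediate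
15 | (2R)-7-(benzyloxy)-2-[4-(benzyloxy)phenyl]-4-methoxy-2H-chromen-5-yl trifluoromethanesulfonate (methyl enol ether) | COC1=C[C@H](c2ccc(OCc3ccccc3)cc2)Oc2cc(OCc3ccccc3)cc(OS(=O)(=O)C(F)(F)F)c12 | intermediate
16 | (2S,3S)-3-[acetoxy(phenyl)-λ3-iodanyl]-7-(benzyloxy)-2-[4-(benzyloxy)phenyl]-4,4-dimethoxychroman-5-yl trifluoromethanesulfonate (iodanyl group trans to the C2 aryl group; C2 geometry as in 14) | COC1(OC)[C@@H](I(OC(C)=O)c2ccccc2)[C@H](c2ccc(OCc3ccccc3)cc2)Oc2cc(OCc3ccccc3)cc(OS(=O)(=O)C(F)(F)F)c12 | intermediate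
17 | methyl (2R,3R)-6-(benzyloxy)-2-[4-(benzyloxy)phenyl]-4-(trifluoromethanesulfonyloxy)-2,3-dihydro-1-benzofuran-3-carboxylate (2,3-trans) | O=S(=O)(Oc1cc(OCc2ccccc2)cc2c1[C@@H](C(=O)OC)[C@H](c1ccc(OCc3ccccc3)cc1)O2)C(F)(F)F | intermediate
18 | [(2R,3R)-6-(benzyloxy)-2-[4-(benzyloxy)phenyl]-3-(methoxycarbonyl)-2,3-dihydro-1-benzofuran-4-yl]boronic acid | OB(O)c1cc(OCc2ccccc2)cc2c1[C@@H](C(=O)OC)[C@H](c1ccc(OCc3ccccc3)cc1)O2 | intermediate
19 | 4,5,6,7-tetrachloro-1,3-dioxoisoindolin-2-yl (2S,3S)-6-(benzyloxy)-2-[4-(benzyloxy)phenyl]-4-{[4-(benzyloxy)phenyl]ethynyl}-2,3-dihydro-1-benzofuran-3-carboxylate | C(#Cc1ccc(OCc2ccccc2)cc1)c1cc(OCc2ccccc2)cc2c1[C@H](C(=O)ON1C(=O)c3c(Cl)c(Cl)c(Cl)c(Cl)c3C1=O)[C@@H](c1ccc(OCc3ccccc3)cc1)O2 | intermediate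
20 | methyl (2R,3R)-6-(benzyloxy)-2-[4-(benzyloxy)phenyl]-4-[(2S,3S)-6-(benzyloxy)-2-[4-(benzyloxy)phenyl]-4-{[4-(benzyloxy)phenyl]ethynyl}-2,3-dihydro-1-benzofuran-3-yl]-2,3-dihydro-1-benzofuran-3-carboxylate | C(#Cc1ccc(OCc2ccccc2)cc1)c1cc(OCc2ccccc2)cc2c1[C@H](c1cc(OCc3ccccc3)cc3c1[C@@H](C(=O)OC)[C@H](c1ccc(OCc4ccccc4)cc1)O3)[C@@H](c1ccc(OCc3ccccc3)cc1)O2 | intermediate
21 | (2R,3R)-6-(benzyloxy)-2-[4-(benzyloxy)phenyl]-4-[(2S,3S)-6-(benzyloxy)-2-[4-(benzyloxy)phenyl]-4-{[4-(benzyloxy)phenyl]ethynyl}-2,3-dihydro-1-benzofuran-3-yl]-2,3-dihydro-1-benzofuran-3-carboxylic acid | C(#Cc1ccc(OCc2ccccc2)cc1)c1cc(OCc2ccccc2)cc2c1[C@H](c1cc(OCc3ccccc3)cc3c1[C@@H](C(=O)O)[C@H](c1ccc(OCc4ccccc4)cc1)O3)[C@@H](c1ccc(OCc3ccccc3)cc1)O2 | intermediate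
22 | [3,5-bis(benzyloxy)phenyl]boronic acid | OB(O)c1cc(OCc2ccccc2)cc(OCc2ccccc2)c1 | starting material
23 | 4,5,6,7-tetrachloro-1,3-dioxoisoindolin-2-yl ester of acid 21 | C(#Cc1ccc(OCc2ccccc2)cc1)c1cc(OCc2ccccc2)cc2c1[C@H](c1cc(OCc3ccccc3)cc3c1[C@@H](C(=O)ON1C(=O)c4c(Cl)c(Cl)c(Cl)c(Cl)c4C1=O)[C@H](c1ccc(OCc4ccccc4)cc1)O3)[C@@H](c1ccc(OCc3ccccc3)cc1)O2 | intermediate
24 | (2S,3S)-6-(benzyloxy)-2-[4-(benzyloxy)phenyl]-4-{[4-(benzyloxy)phenyl]ethynyl}-3-[(2R,3R)-6-(benzyloxy)-2-[4-(benzyloxy)phenyl]-3-[3,5-bis(benzyloxy)phenyl]-2,3-dihydro-1-benzofuran-4-yl]-2,3-dihydro-1-benzofuran | C(#Cc1ccc(OCc2ccccc2)cc1)c1cc(OCc2ccccc2)cc2c1[C@H](c1cc(OCc3ccccc3)cc3c1[C@@H](c1cc(OCc4ccccc4)cc(OCc4ccccc4)c1)[C@H](c1ccc(OCc4ccccc4)cc1)O3)[C@@H](c1ccc(OCc3ccccc3)cc1)O2 | intermediate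
25 | hepta-O-benzyl-cis-miyabenol C (Z alkene; 2S,3S,2'R,3'R) | c1ccccc1COc1ccc(/C=C\c2cc(OCc3ccccc3)cc3c2[C@H](c2cc(OCc4ccccc4)cc4c2[C@@H](c2cc(OCc5ccccc5)cc(OCc5ccccc5)c2)[C@H](c2ccc(OCc5ccccc5)cc2)O4)[C@@H](c2ccc(OCc4ccccc4)cc2)O3)cc1 | intermediate
26 | cis-miyabenol C | Oc1ccc(/C=C\c2cc(O)cc3c2[C@H](c2cc(O)cc4c2[C@@H](c2cc(O)cc(O)c2)[C@H](c2ccc(O)cc2)O4)[C@@H](c2ccc(O)cc2)O3)cc1 | target

**Totals**

Total step count: 15.
Longest linear sequence: 10 steps (steps 1–5 and 11–15 from 1; the branch from 10 through steps 6–10 and 11–15 is equally long).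

**Steps most likely to fail**

Step 11 (fragment union). What may go wrong: the hindered benzylic C3 radical escapes capture by the ortho-substituted aryl–nickel species and dimerises or abstracts hydrogen, while the boronic acid protodeboronates or adds across the alkyne at 75 °C. The fallback sets out from 18 and 9 and returns at 20. Bromodeboronation of 18 with CuBr2 in MeOH–H2O at 80 °C would give methyl (2R,3R)-6-(benzyloxy)-2-[4-(benzyloxy)phenyl]-4-bromo-2,3-dihydro-1-benzofuran-3-carboxylate F1. F1 and the free acid 9 would then be joined at room temperature by metallaphotoredox decarboxylative arylation (Ir[dF(CF3)ppy]2(dtbbpy)PF6, NiCl2·glyme, dtbbpy, Cs2CO3, DMF, blue LEDs). Here the radical comes from oxidation of the carboxylate and the aryl group enters by oxidative addition of the bromide to nickel, so no boronic acid and no heating are needed.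

Step 13 (second arylation). What may go wrong: radical capture at C3', which lies next to the whole first dihydrobenzofuran unit, is too slow, or activation of the crowded acid stays incomplete. The fallback changes the order of events, sets out from 17 and returns at 24. Hydrolysis of 17 with Me3SnOH in ClCH2CH2Cl at 80 °C (triflate kept) would give (2R,3R)-6-(benzyloxy)-2-[4-(benzyloxy)phenyl]-4-(trifluoromethanesulfonyloxy)-2,3-dihydro-1-benzofuran-3-carboxylic acid F2. Metallaphotoredox decarboxylative arylation of F2 with 1-bromo-3,5-bis(benzyloxy)benzene (same Ir/Ni system; bipyridine-ligated nickel adds to the aryl bromide in preference to the hindered aryl triflate) would give (2R,3R)-6-(benzyloxy)-2-[4-(benzyloxy)phenyl]-3-[3,5-bis(benzyloxy)phenyl]-2,3-dihydro-1-benzofuran-4-yl trifluoromethanesulfonate F3. Borylation as in step 10 would give [(2R,3R)-6-(benzyloxy)-2-[4-(benzyloxy)phenyl]-3-[3,5-bis(benzyloxy)phenyl]-2,3-dihydro-1-benzofuran-4-yl]boronic acid F4. F4 is then coupled with acid 9 (activated as 19) under the conditions of step 11, which leads directly to 24, so the crowded C3' position is arylated on the small fragment.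

Step 3 (key ring contraction). What may go wrong: the electron-rich C2 aryl group migrates instead of ring A (2,3-shift towards the isoflavone), elimination to the flavone takes over, or ketal formation at the peri-substituted ketone is too slow. The fallback is a Wolff ring contraction, in which only the acyl substituent (the ring A carbon) can migrate to C3; it sets out from 3 and returns at 6.
- Enolisation of 3 with LiHMDS at −78 °C and acylation with CF3CO2CH2CF3 would give (2S)-7-(benzyloxy)-2-[4-(benzyloxy)phenyl]-4-oxo-3-(trifluoroacetyl)chroman-5-yl trifluoromethanesulfonate F5, used without isolation.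
- Detrifluoroacetylative diazo transfer (MsN3, Et3N, H2O, MeCN) would give (2R)-7-(benzyloxy)-2-[4-(benzyloxy)phenyl]-3-diazo-4-oxochroman-5-yl trifluoromethanesulfonate F6 (C2 geometry unchanged).
- Irradiation of F6 in MeOH (Pyrex, medium-pressure Hg lamp) would expel N2 and move the ring A carbon from C4 to C3, giving the ketene (2R)-6-(benzyloxy)-2-[4-(benzyloxy)phenyl]-3-(oxomethylidene)-2,3-dihydro-1-benzofuran-4-yl trifluoromethanesulfonate F7.
- Methanol traps F7 as a mixture of 6 and its cis epimer, methyl (2S,3R)-6-(benzyloxy)-2-[4-(benzyloxy)phenyl]-4-(trifluoromethanesulfonyloxy)-2,3-dihydro-1-benzofuran-3-carboxylate F8.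
- DBU in CH2Cl2 would equilibrate F8 at C3 to the trans ester 6.

Further compounds
F1 | step 11 | methyl (2R,3R)-6-(benzyloxy)-2-[4-(benzyloxy)phenyl]-4-bromo-2,3-dihydro-1-benzofuran-3-carboxylate | Brc1cc(OCc2ccccc2)cc2c1[C@@H](C(=O)OC)[C@H](c1ccc(OCc3ccccc3)cc1)O2
F2 | step 13 | (2R,3R)-6-(benzyloxy)-2-[4-(benzyloxy)phenyl]-4-(trifluoromethanesulfonyloxy)-2,3-dihydro-1-benzofuran-3-carboxylic acid | O=S(=O)(Oc1cc(OCc2ccccc2)cc2c1[C@@H](C(=O)O)[C@H](c1ccc(OCc3ccccc3)cc1)O2)C(F)(F)F
F3 | step 13 | (2R,3R)-6-(benzyloxy)-2-[4-(benzyloxy)phenyl]-3-[3,5-bis(benzyloxy)phenyl]-2,3-dihydro-1-benzofuran-4-yl trifluoromethanesulfonate | O=S(=O)(Oc1cc(OCc2ccccc2)cc2c1[C@@H](c1cc(OCc3ccccc3)cc(OCc3ccccc3)c1)[C@H](c1ccc(OCc3ccccc3)cc1)O2)C(F)(F)F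
F4 | step 13 | [(2R,3R)-6-(benzyloxy)-2-[4-(benzyloxy)phenyl]-3-[3,5-bis(benzyloxy)phenyl]-2,3-dihydro-1-benzofuran-4-yl]boronic acid | OB(O)c1cc(OCc2ccccc2)cc2c1[C@@H](c1cc(OCc3ccccc3)cc(OCc3ccccc3)c1)[C@H](c1ccc(OCc3ccccc3)cc1)O2
F5 | step 3 | (2S)-7-(benzyloxy)-2-[4-(benzyloxy)phenyl]-4-oxo-3-(trifluoroacetyl)chroman-5-yl trifluoromethanesulfonate (C3 epimers and enol form) | O=C1C(C(=O)C(F)(F)F)[C@@H](c2ccc(OCc3ccccc3)cc2)Oc2cc(OCc3ccccc3)cc(OS(=O)(=O)C(F)(F)F)c12
F6 | step 3 | (2R)-7-(benzyloxy)-2-[4-(benzyloxy)phenyl]-3-diazo-4-oxochroman-5-yl trifluoromethanesulfonate | O=C1C(=[N+]=[N-])[C@@H](c2ccc(OCc3ccccc3)cc2)Oc2cc(OCc3ccccc3)cc(OS(=O)(=O)C(F)(F)F)c12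
F7 | step 3 | (2R)-6-(benzyloxy)-2-[4-(benzyloxy)phenyl]-3-(oxomethylidene)-2,3-dihydro-1-benzofuran-4-yl trifluoromethanesulfonate (ketene) | O=C=C1[C@@H](c2ccc(OCc3ccccc3)cc2)Oc2cc(OCc3ccccc3)cc(OS(=O)(=O)C(F)(F)F)c12
F8 | step 3 | methyl (2S,3R)-6-(benzyloxy)-2-[4-(benzyloxy)phenyl]-4-(trifluoromethanesulfonyloxy)-2,3-dihydro-1-benzofuran-3-carboxylate (2,3-cis) | O=S(=O)(Oc1cc(OCc2ccccc2)cc2c1[C@@H](C(=O)OC)[C@@H](c1ccc(OCc3ccccc3)cc1)O2)C(F)(F)F
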